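The target is EGCG joined through C4 to C6' of a (+)-gallocatechin unit. Because C4' is an unsubstituted CH2 ortho to O1' on ring D, ring F is disconnected into an ortho-quinone methide (O1', C8a', C4a', C4') and a two-carbon C3'–C2' aldehyde carrying O3'. One enamine-catalysed operation forms C3'–C4' and O1'–C2', closes ring F as a lactol and sets C3'. Its precursor is perbenzylated EGCG bearing at C4 a phloroglucinol-derived ring D with O5' and O7' benzylated, O1' free and a tosylmethyl group at C4a'. Ring E then enters at C2' as a tris(benzyloxy)phenyl nucleophile, so one hydrogenolysis frees every phenol.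

Key step: step 9

Remark on locants: the upper flavan is rings A, C, B (unprimed atoms); the lower flavan is rings D, F, E (primed atoms). "Octa-O-benzyl-EGCG" in the names below means EGCG with all eight phenols as benzyl ethers.
Assumption on the sense of induction: the aldehyde-derived E-enamine is taken to react on the face away from the CPh2OSiMe3 group, as such enamines do with other Michael acceptors; on that basis the (R)-catalyst is specified for 3'S.
Assumption on supply: (−)-epigallocatechin, 3,4,5-tris(benzyloxy)benzoic acid and 5-bromobenzene-1,2,3-triol are taken as purchasable starting materials.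

**Route**

Step 1
Reactants: 1 (−)-epigallocatechin (EGC, 2R,3R)
Product: 2 penta-O-benzyl-(−)-epigallocatechin (all five phenols of rings A and B benzylated, 3-OH free)
Conditions: BnBr (6 equiv), K2CO3 (6 equiv), DMF (degassed), Ar, 0 °C → rt
Reagents that add atoms: benzyl bromide, BrCc1ccccc1
Why: Williamson O-benzylation in which carbonate deprotonates only the five phenols and leaves the secondary 3-hydroxyl untouched; exclusion of oxygen and a low temperature should protect the pyrogallol ring B and the C2 centre, because fast O-alkylation of the ring B 4-hydroxyl shuts down the quinone-methide pathway for C2 epimerisation.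

Step 2
Reactants: 2 penta-O-benzyl-(−)-epigallocatechin
Product: 3 4β-(2-ethoxyethoxy)-penta-O-benzyl-(−)-epigallocatechin (C4–O trans to the 3-OH)
Conditions: DDQ (2 equiv), 2-ethoxyethanol (5 equiv), CH2Cl2, rt
Reagents that add atoms: 2-ethoxyethanol, CCOCCO
Why: DDQ oxidation of the benzylic C4–H of a benzylated flavan-3-ol with a free 3-hydroxyl in the presence of an alcohol (oxidative C–H etherification) is established for this class, the gallocatechin series included; the alkoxy group should enter trans to the 3-hydroxyl, but this centre only serves as a leaving group for step 4.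

Step 3
Reactants: 3 4β-(2-ethoxyethoxy)-penta-O-benzyl-(−)-epigallocatechin; 4 3,4,5-tris(benzyloxy)benzoic acid
Product: 5 4β-(2-ethoxyethoxy)-octa-O-benzyl-EGCG
Conditions: 4 (1.5 equiv), DCC (1.6 equiv), DMAP (0.5 equiv), CH2Cl2, 0 °C → rt
Reagents that add atoms: none
Why: Steglich esterification, in which the O-acylisourea of 4 passes its acyl group through the N-acylpyridinium ion to the hindered secondary 3-hydroxyl under near-neutral conditions that should spare the acid-labile C4 ether; the C3–O bond is not broken, so C3 keeps its configuration.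

Step 4
Reactants: 5 4β-(2-ethoxyethoxy)-octa-O-benzyl-EGCG; 6 phloroglucinol
Product: 8 4β-(2,4,6-trihydroxyphenyl)-octa-O-benzyl-EGCG, via C4 benzylic cation 7 (not isolated)
Conditions: 6 (8 equiv), BF3·OEt2 (1 equiv), THF/CH2Cl2 1:1, −20 → 0 °C
Reagents that add atoms: none
Why: Lewis-acid Friedel–Crafts alkylation: BF3 removes the C4 alkoxy group to give cation 7, whose α face is covered by the participating 3-O-galloyl group and by ring B, so threefold-symmetric phloroglucinol (one possible regioisomer, used in excess against double alkylation) should attack from the β face and set C4 in the 3,4-trans (4β) sense.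

Step 5
Reactants: 8 4β-(2,4,6-trihydroxyphenyl)-octa-O-benzyl-EGCG
Product: 9 ring D 4-O-triisopropylsilyl ether [ring D = 2,6-dihydroxy-4-(triisopropylsilyloxy)phenyl]
Conditions: iPr3SiCl (1.05 equiv), imidazole (2.5 equiv), DMF, 0 °C
Reagents that add atoms: chlorotriisopropylsilane, CC(C)[Si](Cl)(C(C)C)C(C)C
Why: Sterically governed, imidazole-mediated silylation: the 4-hydroxyl of ring D has two ortho hydrogens whereas each ortho hydroxyl is flanked by the crowded C4 methine, so about one equivalent of the bulky chlorosilane should mark only the oxygen that must later become O1'.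

Step 6
Reactants: 9 ring D 4-O-triisopropylsilyl ether
Product: 10 ring D 2,6-di-O-benzyl 4-O-triisopropylsilyl ether
Conditions: BnBr (4 equiv), K2CO3 (4 equiv), Bu4NI (cat.), DMF (anhydrous), rt
Reagents that add atoms: benzyl bromide, BrCc1ccccc1
Why: Williamson O-benzylation of the two remaining phenols in a dipolar aprotic solvent (O- over C-alkylation), conditions that an aryl triisopropylsilyl ether and the gallate ester should tolerate at room temperature.

Step 7
Reactants: 10 ring D 2,6-di-O-benzyl 4-O-triisopropylsilyl ether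
Product: 11 ring D phenol [ring D = 2,6-bis(benzyloxy)-4-hydroxyphenyl; the free OH is the future O1']
Conditions: Bu4NF (1.2 equiv), AcOH (1.2 equiv), THF, 0 °C
Reagents that add atoms: none
Why: Fluoride-induced Si–O cleavage, buffered with acetic acid to keep the medium near neutral for the gallate ester, should unmask the single phenol of ring D.

Step 8
Reactants: 11 ring D phenol
Product: 12 ring D sulfone [ring D = 2,6-bis(benzyloxy)-4-hydroxy-3-(tosylmethyl)phenyl], the precursor of the key step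
Conditions: (CH2O)n (1.05 equiv), TolSO2Na (3 equiv), HCO2H/THF/H2O, rt
Reagents that add atoms: formaldehyde (as paraformaldehyde), C=O; sodium p-toluenesulfinate, [Na+].[O-]S(=O)c1ccc(C)cc1
Why: Three-component Mannich-type sulfonylmethylation of an electron-rich phenol: hydroxymethylation ortho to the only free hydroxyl (the two ortho positions are equivalent by rotation about the C4–ring D bond) is followed by acid-promoted replacement of OH by the S-nucleophilic sulfinate, with one equivalent of formaldehyde and excess sulfinate used to hold back a second substitution.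

Step 9
Reactants: 12 ring D sulfone; 13 benzyloxyacetaldehyde
Product: 17 ring F lactol of the perbenzylated dimer (3'S; anomeric mixture; trans anomer drawn), via ortho-quinone methide 14 (not isolated), via E-enamine 15 (not isolated), via hydroxy aldehyde 16 (not isolated)
Conditions: (R)-2-[diphenyl(trimethylsilyloxy)methyl]pyrrolidine (20 mol%), 13 (3 equiv), NaHCO3 (2 equiv), CH2Cl2/H2O, 0 °C → rt, 12 added slowly
Reagents that add atoms: none
Why: Bicarbonate deprotonates the free phenol and p-toluenesulfinate is expelled, releasing ortho-quinone methide 14, whose only carbonyl oxygen is the future O1' because O5' and O7' are benzylated, while the amine condenses with 13 to E-enamine 15. The enamine carbon that becomes C3' adds to the exocyclic methylene C4' (conjugate addition that re-aromatises ring D), and hydrolysis of the iminium ion gives hydroxy aldehyde 16 and returns the amine. Ring F then closes by 6-exo-trig attack of O1' on the C2' carbonyl to give the lactol; the closest known reaction type is the diarylprolinol-silyl-ether-catalysed formal [4+2] (Michael addition, then hemiacetalisation) of ortho-quinone methides generated in situ from 2-(sulfonylmethyl)phenols with enolisable aldehydes. C3' is set by the catalyst alone, since the CPh2OSiMe3 group blocks one face of the s-trans E-enamine and the (R)-catalyst should expose the face that gives 3'S, the existing stereocentres being too remote to interfere; the anomeric C2' is uncontrolled and irrelevant because it is planarised in step 13. The step needs capture by the enamine to outrun quinone methide oligomerisation and aldehyde self-aldolisation, which the slow, base-limited release of 14 into excess 13 should secure, and it needs 4→6 connectivity, which the single free phenol para to the interflavan bond guarantees.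

Step 10
Reactants: 17 ring F lactol
Product: 18 ring F lactol acetate (anomeric mixture; trans anomer drawn)
Conditions: Ac2O (3 equiv), pyridine, DMAP (cat.), CH2Cl2, 0 °C
Reagents that add atoms: acetic anhydride, CC(=O)OC(C)=O
Why: DMAP-catalysed acyl transfer converts the lactol hydroxyl into a better leaving group for oxocarbenium formation; either anomer serves.

Step 11
Reactants: 19 5-bromobenzene-1,2,3-triol
Product: 20 5-bromo-1,2,3-tris(benzyloxy)benzene
Conditions: BnBr (3.6 equiv), K2CO3 (4 equiv), DMF (degassed), Ar, rt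
Reagents that add atoms: benzyl bromide, BrCc1ccccc1
Why: Williamson O-benzylation of the pyrogallol under carbonate with exclusion of oxygen; benzyl ethers are chosen for ring E because methyl ethers would survive the final hydrogenolysis.

Step 12
Reactants: 20 5-bromo-1,2,3-tris(benzyloxy)benzene
Product: 23 potassium trifluoro[3,4,5-tris(benzyloxy)phenyl]borate, via aryllithium 21 (not isolated), via lithium triisopropoxyborate 22 (not isolated)
Conditions: n-BuLi (1.05 equiv), THF, −78 °C; B(OiPr)3 (1.3 equiv), −78 °C → rt; aq. KHF2 (4 equiv), rt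
Reagents that add atoms: triisopropyl borate, CC(C)OB(OC(C)C)OC(C)C; potassium hydrogen difluoride, [K+].[F-].F
Why: Bromine–lithium exchange at −78 °C, electrophilic borylation of aryllithium 21 to borate 22 and fluoride exchange with aqueous KHF2 form the standard one-flask route to potassium aryltrifluoroborates.

Step 13
Reactants: 18 ring F lactol acetate; 23 potassium trifluoro[3,4,5-tris(benzyloxy)phenyl]borate
Product: 25 tetradeca-O-benzyl target (2'R,3'S; 2',3'-trans), via oxocarbenium ion 24 (not isolated)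
Conditions: 23 (2 equiv), BF3·OEt2 (2.5 equiv), MeCN/CH2Cl2, −40 → 0 °C
Reagents that add atoms: none
Why: BF3·OEt2 ionises the anomeric acetate to oxocarbenium ion 24, which is arylated at C2' through the ipso carbon of the electron-rich aryltrifluoroborate (the known Lewis-acid addition of potassium organotrifluoroborates to cyclic O-acyl and O-alkyl acetals); the bulky aryl group should enter anti to the adjacent 3'-benzyloxy group of the half-chair cation and give the diequatorial 2',3'-trans flavan, the C–B bond fixing the 3,4,5-oxygenation pattern of ring E.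

Step 14
Reactants: 25 tetradeca-O-benzyl target
Product: 26 EGCG-(4β→6)-(+)-gallocatechin (target)
Conditions: H2 (1 atm), Pd(OH)2/C, THF/MeOH/H2O, rt
Reagents that add atoms: none
Why: Global hydrogenolysis of the fourteen benzyl ethers under neutral conditions, which are known to spare the gallate ester, the C2–O1 benzylic ether bonds and the interflavan bond of flavan-3-ol oligomers, so no stereocentre is touched.

**Compound list**

1 | (−)-epigallocatechin (EGC; 2R,3R) | O[C@@H]1Cc2c(O)cc(O)cc2O[C@@H]1c1cc(O)c(O)c(O)c1 | starting material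

2 | penta-O-benzyl-(−)-epigallocatechin (five phenols benzylated, 3-OH free) | O[C@@H]1Cc2c(OCc9ccccc9)cc(OCc9ccccc9)cc2O[C@@H]1c1cc(OCc9ccccc9)c(OCc9ccccc9)c(OCc9ccccc9)c1 | intermediate

3 | 4β-(2-ethoxyethoxy)-penta-O-benzyl-(−)-epigallocatechin (2,3-cis, 3,4-trans) | O[C@@H]1[C@@H](OCCOCC)c2c(OCc9ccccc9)cc(OCc9ccccc9)cc2O[C@@H]1c1cc(OCc9ccccc9)c(OCc9ccccc9)c(OCc9ccccc9)c1 | intermediate

4 | 3,4,5-tris(benzyloxy)benzoic acid | OC(=O)c1cc(OCc2ccccc2)c(OCc2ccccc2)c(OCc2ccccc2)c1 | starting material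

5 | 4β-(2-ethoxyethoxy)-octa-O-benzyl-EGCG (2,3-cis, 3,4-trans) | O=C(O[C@@H]1[C@@H](OCCOCC)c2c(OCc9ccccc9)cc(OCc9ccccc9)cc2O[C@@H]1c1cc(OCc9ccccc9)c(OCc9ccccc9)c(OCc9ccccc9)c1)c1cc(OCc9ccccc9)c(OCc9ccccc9)c(OCc9ccccc9)c1 | intermediate

6 | phloroglucinol | Oc1cc(O)cc(O)c1 | starting material

7 | C4 benzylic cation of octa-O-benzyl-EGCG (not isolated) | O=C(O[C@@H]1[CH+]c2c(OCc9ccccc9)cc(OCc9ccccc9)cc2O[C@@H]1c1cc(OCc9ccccc9)c(OCc9ccccc9)c(OCc9ccccc9)c1)c1cc(OCc9ccccc9)c(OCc9ccccc9)c(OCc9ccccc9)c1 | intermediate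

8 | 4β-(2,4,6-trihydroxyphenyl)-octa-O-benzyl-EGCG (3,4-trans) | O=C(O[C@@H]1[C@@H](c2c(O)cc(O)cc2O)c2c(OCc9ccccc9)cc(OCc9ccccc9)cc2O[C@@H]1c1cc(OCc9ccccc9)c(OCc9ccccc9)c(OCc9ccccc9)c1)c1cc(OCc9ccccc9)c(OCc9ccccc9)c(OCc9ccccc9)c1 | intermediate

9 | 4β-[2,6-dihydroxy-4-(triisopropylsilyloxy)phenyl]-octa-O-benzyl-EGCG | O=C(O[C@@H]1[C@@H](c2c(O)cc(O[Si](C(C)C)(C(C)C)C(C)C)cc2O)c2c(OCc9ccccc9)cc(OCc9ccccc9)cc2O[C@@H]1c1cc(OCc9ccccc9)c(OCc9ccccc9)c(OCc9ccccc9)c1)c1cc(OCc9ccccc9)c(OCc9ccccc9)c(OCc9ccccc9)c1 | intermediate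

10 | 4β-[2,6-bis(benzyloxy)-4-(triisopropylsilyloxy)phenyl]-octa-O-benzyl-EGCG | O=C(O[C@@H]1[C@@H](c2c(OCc9ccccc9)cc(O[Si](C(C)C)(C(C)C)C(C)C)cc2OCc9ccccc9)c2c(OCc9ccccc9)cc(OCc9ccccc9)cc2O[C@@H]1c1cc(OCc9ccccc9)c(OCc9ccccc9)c(OCc9ccccc9)c1)c1cc(OCc9ccccc9)c(OCc9ccccc9)c(OCc9ccccc9)c1 | intermediate

11 | 4β-[2,6-bis(benzyloxy)-4-hydroxyphenyl]-octa-O-benzyl-EGCG | O=C(O[C@@H]1[C@@H](c2c(OCc9ccccc9)cc(O)cc2OCc9ccccc9)c2c(OCc9ccccc9)cc(OCc9ccccc9)cc2O[C@@H]1c1cc(OCc9ccccc9)c(OCc9ccccc9)c(OCc9ccccc9)c1)c1cc(OCc9ccccc9)c(OCc9ccccc9)c(OCc9ccccc9)c1 | intermediate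

12 | 4β-[2,6-bis(benzyloxy)-4-hydroxy-3-(tosylmethyl)phenyl]-octa-O-benzyl-EGCG (precursor of the key step) | O=C(O[C@@H]1[C@@H](c2c(OCc9ccccc9)cc(O)c(CS(=O)(=O)c4ccc(C)cc4)c2OCc9ccccc9)c2c(OCc9ccccc9)cc(OCc9ccccc9)cc2O[C@@H]1c1cc(OCc9ccccc9)c(OCc9ccccc9)c(OCc9ccccc9)c1)c1cc(OCc9ccccc9)c(OCc9ccccc9)c(OCc9ccccc9)c1 | intermediate

13 | benzyloxyacetaldehyde | O=CCOCc1ccccc1 | starting material

14 | ortho-quinone methide of ring D (C8a'=O, C4a'=C4'H2; not isolated) | O=C(O[C@@H]1[C@@H](C2=C(OCc9ccccc9)C(=C)C(=O)C=C2OCc9ccccc9)c2c(OCc9ccccc9)cc(OCc9ccccc9)cc2O[C@@H]1c1cc(OCc9ccccc9)c(OCc9ccccc9)c(OCc9ccccc9)c1)c1cc(OCc9ccccc9)c(OCc9ccccc9)c(OCc9ccccc9)c1 | intermediate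

15 | E-enamine of 13 and the (R)-catalyst, (R)-1-[(E)-2-(benzyloxy)ethenyl]-2-[diphenyl(trimethylsilyloxy)methyl]pyrrolidine (not isolated) | C[Si](C)(C)OC(c1ccccc1)(c1ccccc1)[C@H]1CCCN1/C=C/OCc1ccccc1 | intermediate

16 | hydroxy aldehyde: ring D carrying free O1'–H and a (2S)-2-(benzyloxy)-3-oxopropyl chain at C4a' (not isolated) | O=C(O[C@@H]1[C@@H](c2c(OCc9ccccc9)cc(O)c(C[C@H](OCc9ccccc9)C=O)c2OCc9ccccc9)c2c(OCc9ccccc9)cc(OCc9ccccc9)cc2O[C@@H]1c1cc(OCc9ccccc9)c(OCc9ccccc9)c(OCc9ccccc9)c1)c1cc(OCc9ccccc9)c(OCc9ccccc9)c(OCc9ccccc9)c1 | intermediate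

17 | ring F lactol: octa-O-benzyl-EGCG-(4β→6)-[(3S)-3,5,7-tris(benzyloxy)chroman-2-ol] (product of the key step; trans anomer drawn) | O=C(O[C@@H]1[C@@H](c2c(OCc9ccccc9)cc3c(c2OCc9ccccc9)C[C@H](OCc9ccccc9)[C@@H](O)O3)c2c(OCc9ccccc9)cc(OCc9ccccc9)cc2O[C@@H]1c1cc(OCc9ccccc9)c(OCc9ccccc9)c(OCc9ccccc9)c1)c1cc(OCc9ccccc9)c(OCc9ccccc9)c(OCc9ccccc9)c1 | intermediate

18 | ring F lactol acetate (2'-O-acetyl derivative of 17; trans anomer drawn) | O=C(O[C@@H]1[C@@H](c2c(OCc9ccccc9)cc3c(c2OCc9ccccc9)C[C@H](OCc9ccccc9)[C@@H](OC(C)=O)O3)c2c(OCc9ccccc9)cc(OCc9ccccc9)cc2O[C@@H]1c1cc(OCc9ccccc9)c(OCc9ccccc9)c(OCc9ccccc9)c1)c1cc(OCc9ccccc9)c(OCc9ccccc9)c(OCc9ccccc9)c1 | intermediate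

19 | 5-bromobenzene-1,2,3-triol | Oc1cc(Br)cc(O)c1O | starting material

20 | 5-bromo-1,2,3-tris(benzyloxy)benzene | Brc1cc(OCc2ccccc2)c(OCc2ccccc2)c(OCc2ccccc2)c1 | intermediate

21 | [3,4,5-tris(benzyloxy)phenyl]lithium (not isolated) | [Li]c1cc(OCc2ccccc2)c(OCc2ccccc2)c(OCc2ccccc2)c1 | intermediate

22 | lithium triisopropoxy[3,4,5-tris(benzyloxy)phenyl]borate (not isolated) | [Li+].CC(C)O[B-](OC(C)C)(OC(C)C)c1cc(OCc2ccccc2)c(OCc2ccccc2)c(OCc2ccccc2)c1 | intermediate

23 | potassium trifluoro[3,4,5-tris(benzyloxy)phenyl]borate | [K+].F[B-](F)(F)c1cc(OCc2ccccc2)c(OCc2ccccc2)c(OCc2ccccc2)c1 | intermediate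

24 | ring F oxocarbenium ion (O1'=C2', 3'S) as its acetoxytrifluoroborate (not isolated) | O=C(O[C@@H]1[C@@H](c2c(OCc9ccccc9)cc3c(c2OCc9ccccc9)C[C@H](OCc9ccccc9)C=[O+]3)c2c(OCc9ccccc9)cc(OCc9ccccc9)cc2O[C@@H]1c1cc(OCc9ccccc9)c(OCc9ccccc9)c(OCc9ccccc9)c1)c1cc(OCc9ccccc9)c(OCc9ccccc9)c(OCc9ccccc9)c1.CC(=O)O[B-](F)(F)F | intermediate

25 | tetradeca-O-benzyl-EGCG-(4β→6)-(+)-gallocatechin (2R,3R,4β; 2'R,3'S) | O=C(O[C@@H]1[C@@H](c2c(OCc9ccccc9)cc3c(c2OCc9ccccc9)C[C@H](OCc9ccccc9)[C@@H](c2cc(OCc9ccccc9)c(OCc9ccccc9)c(OCc9ccccc9)c2)O3)c2c(OCc9ccccc9)cc(OCc9ccccc9)cc2O[C@@H]1c1cc(OCc9ccccc9)c(OCc9ccccc9)c(OCc9ccccc9)c1)c1cc(OCc9ccccc9)c(OCc9ccccc9)c(OCc9ccccc9)c1 | intermediate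

26 | EGCG-(4β→6)-(+)-gallocatechin, CNP0271447.2 | O=C(O[C@@H]1[C@@H](c2c(O)cc3c(c2O)C[C@H](O)[C@@H](c2cc(O)c(O)c(O)c2)O3)c2c(O)cc(O)cc2O[C@@H]1c1cc(O)c(O)c(O)c1)c1cc(O)c(O)c(O)c1 | target

**Step count and risk**

Total step count: 14. Longest linear sequence: 12 steps (steps 1 to 10, then 13 and 14); the ring E branch (steps 11 and 12) joins at step 13.

Steps most likely to fail, in order of risk:

Step 9. The unsubstituted, very electron-rich quinone methide may be consumed by self-condensation or by the phenoxide of unreacted 12 before the enamine reaches it. It may also isomerise by hydrogen shift from C4 to a para-quinone methide, which would erase the C4 centre. Further risks are low facial selectivity of the enamine and self-aldolisation of the aldehyde. Fallback, by known chemistry, brings the lower flavan in whole instead of building ring F. Setting out from 5, purchased (+)-gallocatechin F1 is benzylated on its five phenols (BnBr, K2CO3, DMF) to penta-O-benzyl-(+)-gallocatechin F2. N-Bromosuccinimide (CH2Cl2, −78 °C) should brominate the most nucleophilic ring position to give 8-bromo-penta-O-benzyl-(+)-gallocatechin F3. With that position blocked, Friedel–Crafts coupling with 5 (Me3SiOTf, CH2Cl2, −78 °C) can only occur at C6 and should give the 8'-bromo 4β→6 dimer F4. Hydrogenolysis (H2, Pd(OH)2/C, Et3N, THF/MeOH/H2O) then removes the thirteen benzyl groups and the bromine, coming back to the route at 26.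

Step 13. The aryl group may add to the oxocarbenium ion with poor facial selectivity, giving the 2',3'-cis epimer. The arene may also react through a ring C–H position instead of the ipso carbon, or the cation may lose a proton to an enol ether instead of being arylated. Fallback makes the C2'–aryl bond before ring F is closed. Setting out from 17, the Grignard reagent [3,4,5-tris(benzyloxy)phenyl]magnesium bromide F5 (from 20 and Mg in THF; 2.2 equiv) is added at −78 °C to the lactol. The first equivalent deprotonates the lactol hydroxyl, and the aldehyde form should then react faster than the hindered gallate ester. This gives the ring-opened benzylic alcohol F6 as both carbinol epimers. Catalytic camphorsulfonic acid (CH2Cl2, 0 °C) then ionises the carbinol, which is stabilised by the para oxygen of ring E, and O1' closes ring F under thermodynamic control to the 2',3'-trans flavan, coming back to the route at 25.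

Step 8. A second substitution at the other position ortho to O1', capture of the benzylic intermediate by a second arene (diarylmethane formation), or acid-induced loss of sulfinate from the very electron-rich product may erode the precursor. Fallback introduces the carbon at the aldehyde oxidation level, where the first substitution deactivates the ring. Setting out from 11, magnesium-phenoxide-directed ortho-formylation (MgCl2, Et3N, (CH2O)n, MeCN/THF, reflux) should give the salicylaldehyde F7. NaBH4 (THF/MeOH, 0 °C) should give the salicyl alcohol F8, and TolSO2Na in HCO2H/CH2Cl2 should replace its hydroxyl by sulfinate, coming back to the route at 12.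

**Further compounds**

F1 | step 9 | (+)-gallocatechin (2R,3S; purchased) | c1c(O)cc2c(c1O)C[C@H](O)[C@@H](c1cc(O)c(O)c(O)c1)O2

F2 | step 9 | penta-O-benzyl-(+)-gallocatechin | c1c(OCc9ccccc9)cc2c(c1OCc9ccccc9)C[C@H](O)[C@@H](c1cc(OCc9ccccc9)c(OCc9ccccc9)c(OCc9ccccc9)c1)O2

F3 | step 9 | 8-bromo-penta-O-benzyl-(+)-gallocatechin | c1c(OCc9ccccc9)c(Br)c2c(c1OCc9ccccc9)C[C@H](O)[C@@H](c1cc(OCc9ccccc9)c(OCc9ccccc9)c(OCc9ccccc9)c1)O2

F4 | step 9 | octa-O-benzyl-EGCG-(4β→6)-[8-bromo-penta-O-benzyl-(+)-gallocatechin] | O=C(O[C@@H]1[C@@H](c2c(OCc9ccccc9)c(Br)c3c(c2OCc9ccccc9)C[C@H](O)[C@@H](c2cc(OCc9ccccc9)c(OCc9ccccc9)c(OCc9ccccc9)c2)O3)c2c(OCc9ccccc9)cc(OCc9ccccc9)cc2O[C@@H]1c1cc(OCc9ccccc9)c(OCc9ccccc9)c(OCc9ccccc9)c1)c1cc(OCc9ccccc9)c(OCc9ccccc9)c(OCc9ccccc9)c1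

F5 | step 13 | [3,4,5-tris(benzyloxy)phenyl]magnesium bromide | Br[Mg]c1cc(OCc2ccccc2)c(OCc2ccccc2)c(OCc2ccccc2)c1

F6 | step 13 | ring-opened benzylic alcohol: ring D with free O1'–H and a (2S)-2-(benzyloxy)-3-hydroxy-3-[3,4,5-tris(benzyloxy)phenyl]propyl chain at C4a' (carbinol epimers) | O=C(O[C@@H]1[C@@H](c2c(OCc9ccccc9)cc(O)c(C[C@H](OCc9ccccc9)C(O)c3cc(OCc9ccccc9)c(OCc9ccccc9)c(OCc9ccccc9)c3)c2OCc9ccccc9)c2c(OCc9ccccc9)cc(OCc9ccccc9)cc2O[C@@H]1c1cc(OCc9ccccc9)c(OCc9ccccc9)c(OCc9ccccc9)c1)c1cc(OCc9ccccc9)c(OCc9ccccc9)c(OCc9ccccc9)c1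

F7 | step 8 | ring D salicylaldehyde [ring D = 2,6-bis(benzyloxy)-3-formyl-4-hydroxyphenyl] | O=C(O[C@@H]1[C@@H](c2c(OCc9ccccc9)cc(O)c(C=O)c2OCc9ccccc9)c2c(OCc9ccccc9)cc(OCc9ccccc9)cc2O[C@@H]1c1cc(OCc9ccccc9)c(OCc9ccccc9)c(OCc9ccccc9)c1)c1cc(OCc9ccccc9)c(OCc9ccccc9)c(OCc9ccccc9)c1

F8 | step 8 | ring D salicyl alcohol [ring D = 2,6-bis(benzyloxy)-4-hydroxy-3-(hydroxymethyl)phenyl] | O=C(O[C@@H]1[C@@H](c2c(OCc9ccccc9)cc(O)c(CO)c2OCc9ccccc9)c2c(OCc9ccccc9)cc(OCc9ccccc9)cc2O[C@@H]1c1cc(OCc9ccccc9)c(OCc9ccccc9)c(OCc9ccccc9)c1)c1cc(OCc9ccccc9)c(OCc9ccccc9)c(OCc9ccccc9)c1
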